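**Plan**

- Retrosynthesis: the O1–C5 and exocyclic C–Br bonds are cut together (bromolactonisation of an enynoic acid), then the bond from C5 to the exocyclic carbon (one-carbon homologation of a lactol aldehyde), then the C3–C1' bond between ring and side chain, and last the O–acyl and C1'–Cl bonds of a 1-chlorobutyl ester (butanal plus acetyl chloride).
- Forward: the racemic chloro ester is joined to C3 of 3,4-dibromofuran. The furan ring is then oxidised to a bromomaleic anhydride, reduced to the lactol beside C–Br and opened to an acyclic (Z)-enynoic acid. The butenolide ring is closed last, 5-exo-dig.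
- Enabling feature: the acetoxy-bearing stereocentre C1' sits on sp2 carbon C3 of the five-membered ring, and the neighbouring sp2 carbon C4 carries bromine. Mono-coupling of a symmetric 3,4-dibromofuran leaves exactly this pattern, and its four carbons become C2–C5.
- Stereochemistry: C1' (R) comes from the chiral nickel catalyst, which funnels both enantiomers of the chloride into one product. The (E)-bromomethylidene geometry comes from anti addition in the bromolactonisation.

Key step: step 2

Remark: the target SMILES places the exocyclic bromine cis to C4 (trans to the ring oxygen), i.e. the (5E)-bromomethylidene isomer, and the route is built for that geometry.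

**Step 1**
Reactants: 1 butanal; 2 acetyl chloride
Product: 3 rac-1-chlorobutyl acetate
Conditions: ZnCl2 (2 mol %), neat, −10 °C → rt; distillation under reduced pressure
Reagents that add atoms: none
Why: ZnCl2-catalysed addition of an acyl chloride across an aldehyde carbonyl (α-chloroalkyl ester formation) is long established for unhindered aliphatic aldehydes; the stereocentre is deliberately formed as a racemate because the next step is enantioconvergent.

**Step 2**
Reactants: 3 rac-1-chlorobutyl acetate; 4 3,4-dibromofuran (3 equiv, excess recovered)
Product: 5 (1R)-1-(4-bromofuran-3-yl)butyl acetate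
Conditions: NiBr2(dme) (10 mol %), enantiopure 2,2'-(cyclopropane-1,1-diyl)bis(3a,8a-dihydro-8H-indeno[1,2-d]oxazole) L* (12 mol %; the antipode that gives (R)-5, fixed in a first small run), Mn powder (3 equiv), NaI (0.5 equiv), THF/N,N-dimethylacetamide, 0 °C
Reagents that add atoms: none
Why: Proposed new method: zerovalent nickel bound to the chiral bis(oxazoline) should insert into one of the two equivalent C–Br bonds of 4, while monovalent nickel abstracts the halogen of 3 (chloride, or iodide after exchange with NaI) to release a planar 1-acetoxybutyl radical; capture of this radical by the divalent furylnickel bromide gives a trivalent nickel species that forms the C3–C1' bond by reductive elimination, and Mn returns nickel to its low-valent state. The closest known reaction types are nickel-catalysed enantioconvergent couplings of racemic 1-haloalkyl esters with organozinc reagents and asymmetric reductive cross-electrophile couplings of (hetero)aryl halides with racemic secondary alkyl chlorides; the union of a 1-chloroalkyl ester with a dibromofuran has no direct precedent. No ring is closed. The new stereocentre C1' is controlled by the chiral ligand at the radical-capture and reductive-elimination stage, and since both enantiomers of 3 give the same radical the racemate should converge on (R)-5. The step needs mono- over double coupling and cross- over homo-coupling: the excess of symmetric dibromide and the branched ortho substituent that shields the second C–Br bond should secure the first, the different activation modes of the sp2 bromide and the sp3 chloride the second; there is no regiochemical issue because the two C–Br bonds of 4 are equivalent, and β-bromide loss from the furylnickel would require a 3,4-furyne and is ruled out.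

**Step 3**
Reactants: 5 (1R)-1-(4-bromofuran-3-yl)butyl acetate
Product: 9 (1R)-1-(4-bromo-2,5-dioxo-2,5-dihydrofuran-3-yl)butyl acetate, via endoperoxide 6 (not isolated), via 3-bromo lactol 7 (not isolated), via 4-bromo lactol 8 (not isolated)
Conditions: O2, hν (visible), 5,10,15,20-tetraphenylporphyrin (cat.), iPr2NEt, CH2Cl2, −78 °C; concentrate; then CrO3, H2SO4, acetone, 0 °C
Reagents that add atoms: dioxygen, O=O
Why: [4+2] addition of singlet oxygen to the furan and base-induced Kornblum–DeLaMare collapse of the endoperoxide is the standard entry to 5-hydroxybutenolides, and Jones oxidation of such lactols to maleic anhydrides is routine, so whichever lactol regioisomer predominates both should converge on one anhydride with the acetate and C1' untouched.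

**Step 4**
Reactants: 9 (1R)-1-(4-bromo-2,5-dioxo-2,5-dihydrofuran-3-yl)butyl acetate
Product: 8 (1R)-1-(4-bromo-5-hydroxy-2-oxo-2,5-dihydrofuran-3-yl)butyl acetate (both C5 epimers)
Conditions: LiAlH(OtBu)3 (1.1 equiv), THF, −78 → −40 °C; aqueous work-up
Reagents that add atoms: none
Why: Partial reduction of a cyclic anhydride to the hydroxy-lactone by a bulky alkoxyaluminium hydride is known, and attack should go to the carbonyl next to C–Br because it is the less shielded one (bromine against a branched acetoxyalkyl group) and the more electrophilic one (the other carbonyl is the terminus of a vinylogous acyl bromide), the aluminate surviving at low temperature so that over-reduction and acetate cleavage are avoided; the lactol centre C5 forms without control and is destroyed in step 5.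

**Step 5**
Reactants: 8 (1R)-1-(4-bromo-5-hydroxy-2-oxo-2,5-dihydrofuran-3-yl)butyl acetate
Product: 10 (2E)-3-bromo-2-[(1R)-1-hydroxybutyl]pent-2-en-4-ynoic acid (carboxyl and ethynyl cis)
Conditions: dimethyl (1-diazo-2-oxopropyl)phosphonate (1.5 equiv), K2CO3 (4 equiv), MeOH, 0 °C → rt; then 1 M HCl to pH 2–3
Reagents that add atoms: dimethyl (1-diazo-2-oxopropyl)phosphonate, COP(=O)(OC)C(=[N+]=[N-])C(C)=O
Why: In carbonate/methanol the pseudo-acid opens to the (Z)-formyl carboxylate, whose aldehyde has no α-hydrogen and should undergo Ohira–Bestmann (Seyferth–Gilbert) homologation to the terminal alkyne with the cis arrangement of the former ring carried into the enyne, while the same medium transesterifies the acetate, so the alcohol is expected and is re-acetylated in step 6.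

**Step 6**
Reactants: 10 (2E)-3-bromo-2-[(1R)-1-hydroxybutyl]pent-2-en-4-ynoic acid
Product: 12 (2E)-2-[(1R)-1-acetoxybutyl]-3-bromopent-2-en-4-ynoic acid, via mixed anhydride 11 (not isolated)
Conditions: Ac2O (3 equiv), pyridine, 4-(dimethylamino)pyridine (cat.), CH2Cl2, 0 °C → rt; then H2O/THF, rt; acidic work-up
Reagents that add atoms: acetic anhydride, CC(=O)OC(C)=O
Why: Nucleophile-catalysed O-acetylation of a secondary alcohol is routine, and the carboxylic–acetic mixed anhydride formed alongside should be cleaved by water at its unhindered acetyl carbonyl, leaving the free acid with the acetate in place and C1' unchanged.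

**Step 7**
Reactants: 12 (2E)-2-[(1R)-1-acetoxybutyl]-3-bromopent-2-en-4-ynoic acid
Product: 13 acetoxyfimbrolide, (1R)-1-[(5E)-4-bromo-5-(bromomethylidene)-2-oxo-2,5-dihydrofuran-3-yl]butyl acetate
Conditions: N-bromosuccinimide (1.05 equiv), KHCO3 (cat.), nBu4NOH (cat.), CH2Cl2/H2O, 0 °C → rt, dark
Reagents that add atoms: N-bromosuccinimide, O=C1CCC(=O)N1Br
Why: Bromolactonisation of an alkynoic acid with N-bromosuccinimide proceeds by anti addition of carboxylate oxygen and bromine across the triple bond, and 5-exo-dig closure onto the internal alkyne carbon (Markovnikov sense for a terminal alkyne) should therefore place bromine trans to the ring oxygen and cis to C4, which is the (E) geometry of the target.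

**Compound list**

1 | butanal | CCCC=O | starting material
2 | acetyl chloride | CC(Cl)=O | starting material
3 | rac-1-chlorobutyl acetate | CCCC(Cl)OC(C)=O | intermediate
4 | 3,4-dibromofuran | Brc1cocc1Br | starting material
5 | (1R)-1-(4-bromofuran-3-yl)butyl acetate | CCC[C@@H](OC(C)=O)c1cocc1Br | intermediate
6 | (1R)-1-(6-bromo-2,3,7-trioxabicyclo[2.2.1]hept-5-en-5-yl)butyl acetate (endoperoxide, not isolated) | CCC[C@@H](OC(C)=O)C1=C(Br)C2OOC1O2 | intermediate
7 | (1R)-1-(4-bromo-2-hydroxy-5-oxo-2,5-dihydrofuran-3-yl)butyl acetate (lactol with the carbonyl beside C–Br, not isolated) | CCC[C@@H](OC(C)=O)C1=C(Br)C(=O)OC1O | intermediate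
8 | (1R)-1-(4-bromo-5-hydroxy-2-oxo-2,5-dihydrofuran-3-yl)butyl acetate (transient in step 3, isolated in step 4) | CCC[C@@H](OC(C)=O)C1=C(Br)C(O)OC1=O | intermediate
9 | (1R)-1-(4-bromo-2,5-dioxo-2,5-dihydrofuran-3-yl)butyl acetate | CCC[C@@H](OC(C)=O)C1=C(Br)C(=O)OC1=O | intermediate
10 | (2E)-3-bromo-2-[(1R)-1-hydroxybutyl]pent-2-en-4-ynoic acid | CCC[C@@H](O)/C(C(=O)O)=C(\Br)C#C | intermediate
11 | acetic (2E)-2-[(1R)-1-acetoxybutyl]-3-bromopent-2-en-4-ynoic anhydride (not isolated) | CCC[C@@H](OC(C)=O)/C(C(=O)OC(C)=O)=C(\Br)C#C | intermediate
12 | (2E)-2-[(1R)-1-acetoxybutyl]-3-bromopent-2-en-4-ynoic acid | CCC[C@@H](OC(C)=O)/C(C(=O)O)=C(\Br)C#C | intermediate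
13 | acetoxyfimbrolide, (1R)-1-[(5E)-4-bromo-5-(bromomethylidene)-2-oxo-2,5-dihydrofuran-3-yl]butyl acetate | CCC[C@@H](OC(C)=O)C1=C(Br)/C(=C\Br)OC1=O | target

**Step count**

Total: 7 steps. Longest linear sequence: 7 steps (butanal to 13; 3,4-dibromofuran enters at step 2).

**Steps most likely to fail**

Step 2 (new method). The catalytic cycle may not mesh: insertion into the electron-rich bromofuran may be slower than reductive dimerisation or reduction of the chloro ester, a second coupling may consume the product, or radical capture may occur with poor facial discrimination. The fallback uses known chemistry, sets out from 4 and returns at 5. Bromine–lithium exchange on 4 (nBuLi, Et2O, −78 °C) gives (4-bromofuran-3-yl)lithium F1. Acylation with N-methoxy-N-methylbutanamide gives 1-(4-bromofuran-3-yl)butan-1-one F2. Corey–Bakshi–Shibata reduction ((S)-2-methyl-CBS-oxazaborolidine (cat.), BH3·SMe2, THF, −20 °C), with the bromofuryl group as the large and propyl as the small substituent, should give (1R)-1-(4-bromofuran-3-yl)butan-1-ol F3. Acetylation (Ac2O, pyridine, cat. 4-(dimethylamino)pyridine) then gives 5.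

Step 4. Hydride may be delivered to the wrong carbonyl, may add in conjugate fashion with loss of bromide or acetate, or the aluminate may collapse early so that reduction runs on to the lactone. The fallback fixes the regiochemistry by a silicon tether instead of by reagent preference; it sets out from 5 and returns at 10. Methanolysis of the acetate (K2CO3, MeOH) gives (1R)-1-(4-bromofuran-3-yl)butan-1-ol F3, the same carbinol as in the first fallback. Dehydrogenative O-silylation (Et2SiH2, [Ir(cod)OMe]2 (cat.), THF) gives (R)-[1-(4-bromofuran-3-yl)butoxy]diethylsilane F4. Hydroxyl-directed iridium-catalysed C–H silylation ([Ir(cod)OMe]2, 1,10-phenanthroline, norbornene, THF, 80 °C) can only reach the ring C–H next to the side chain and should close the furan-fused oxasilole (3R)-4-bromo-1,1-diethyl-3-propyl-1,3-dihydrofuro[2,3-c][1,2]oxasilole F5, in which SiEt2 bridges the C1' oxygen and furan C2. Photooxygenation of this 2-silylfuran (O2, hν, 5,10,15,20-tetraphenylporphyrin, CH2Cl2, −78 °C; aqueous work-up) places the lactone carbonyl at the silicon-bearing carbon by silyl migration and should give only 4-bromo-5-hydroxy-3-[(1R)-1-hydroxybutyl]furan-2(5H)-one F6. Under the conditions of step 5 this is homologated directly to 10.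

Step 5. Material may be lost while the bromo-enal sits in basic methanol: methoxide may add to or displace bromide from the unsaturated system, γ-deprotonation at C1' may erode the configuration, or the enynoate may cyclise prematurely. The fallback leaves the protic carbonate system, sets out from 8 and returns at 12, so that 10, 11 and step 6 drop out; it makes no new compound (F0). Lactol 8 is converted into its potassium salt with one equivalent of KOtBu in THF at −78 °C and added to the preformed potassium salt of dimethyl (diazomethyl)phosphonate (KOtBu, THF, −78 °C; Seyferth–Gilbert homologation). The only base then present is the stabilised phosphonate carbanion, no alkoxide nucleophile is in solution, and the acetate should survive.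

**Further compounds**

F1 | step 2 | (4-bromofuran-3-yl)lithium | [Li]c1cocc1Br
F2 | step 2 | 1-(4-bromofuran-3-yl)butan-1-one | CCCC(=O)c1cocc1Br
F3 | step 2 | (1R)-1-(4-bromofuran-3-yl)butan-1-ol | CCC[C@@H](O)c1cocc1Br
F4 | step 4 | (R)-[1-(4-bromofuran-3-yl)butoxy]diethylsilane | CCC[C@@H](O[SiH](CC)CC)c1cocc1Br
F5 | step 4 | (3R)-4-bromo-1,1-diethyl-3-propyl-1,3-dihydrofuro[2,3-c][1,2]oxasilole | CCC[C@H]1O[Si](CC)(CC)c2occ(Br)c21
F6 | step 4 | 4-bromo-5-hydroxy-3-[(1R)-1-hydroxybutyl]furan-2(5H)-one | CCC[C@@H](O)C1=C(Br)C(O)OC1=O
F0 | step 5 | none | none
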